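**Plan**

- Retrosynthetic cuts: first the two C–C bonds of the CH2 bridge, giving prenylated acylphloroglucinol 15 (ring A), a one-carbon unit and chiral trione 11 (ring B). Then, in ring B, the bond between the quaternary carbon and the ring carbonyl (enol) carbon on the bridge side, traced back to the lactone C–O bond of 2-pyranone 8. Then the isobutyryl–CH bond, the lactone and the chain, back to 3-methylpentane-2,4-dione, prenyl bromide and CO2.
- Enabling feature: ring B is a 2-acyl-2-alkylcyclohexane-1,3,5-trione. The enol oxygen on the ring carbon on the methyl side of the quaternary carbon and the ring carbonyl carbon on its other side are 1,3 to each other across that carbon. Ring B is therefore the C-acyl isomer of an enol lactone (a 4-oxy-2-pyranone), whose side-chain methine, acidified by the isobutyryl group, is the future quaternary carbon.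
- Forward order: chain by two dianion reactions on the diketone (prenylation, carboxylation); pyranone ring (a temporary ring, absent from the target) by lactonisation; O-allylation; C-acylation of the side chain; ring switch from pyranone to carbocycle; deallylation; three-component union with ring A through a Mannich base and its ortho-quinone methide.
- Stereochemistry: the single stereocentre (the quaternary carbon of ring B) arises in the ring switch under control of a chiral isothiourea acyl-transfer catalyst. Racemic 8 converges on one enantiomer, and no later step makes or breaks a bond at that carbon.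

Key step: step 6

Remark: the sense of induction of the isothiourea in this ring switch cannot be taken from precedent; both enantiomers of the catalyst are equally available, and the one used is chosen so that (6R)-10 predominates (enolised triones are drawn in the tautomer of the target).

**Route**

Step 1
Reactants: 1 3-methylpentane-2,4-dione; 2 1-bromo-3-methylbut-2-ene (prenyl bromide)
Product: 3 3,8-dimethylnon-7-ene-2,4-dione
Conditions: LiN(i-Pr)2 (2.1 equiv), THF, −78 to 0 °C; 2 (1.0 equiv), −78 to 0 °C; 1 M HCl
Reagents that add atoms: none
Why: Alkylation of a β-diketone dianion, in which the second carbanion at the terminal methyl group is the more nucleophilic site and displaces bromide from the primary allylic bromide (SN2), so the prenyl unit enters at the chain end and not at the central carbon.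

Step 2
Reactants: 3 3,8-dimethylnon-7-ene-2,4-dione
Product: 4 4,9-dimethyl-3,5-dioxodec-8-enoic acid
Conditions: LiN(i-Pr)2 (2.2 equiv), THF, −78 to 0 °C; CO2 (gas), −78 °C; cold 1 M HCl; used at once
Reagents that add atoms: carbon dioxide, O=C=O
Why: Carboxylation of a β-diketone dianion, in which the second deprotonation takes place at the methyl rather than the methylene terminus (less substituted α-carbon), the terminal carbanion adds to CO2 and the carboxylate formed is inert to further reaction.

Step 3
Reactants: 4 4,9-dimethyl-3,5-dioxodec-8-enoic acid
Product: 5 4-hydroxy-5-methyl-6-(4-methylpent-3-en-1-yl)-2H-pyran-2-one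
Conditions: Ac2O, rt
Reagents that add atoms: none
Why: Cyclodehydration (lactonisation) of a β,δ-diketo acid, in which the mixed anhydride is acylated intramolecularly by the δ-enol oxygen to give the 4-hydroxy-2-pyranone at room temperature, so that the β-keto acid should not decarboxylate and the trisubstituted alkene stays untouched.

Step 4
Reactants: 5 4-hydroxy-5-methyl-6-(4-methylpent-3-en-1-yl)-2H-pyran-2-one
Product: 6 5-methyl-6-(4-methylpent-3-en-1-yl)-4-(prop-2-en-1-yloxy)-2H-pyran-2-one
Conditions: allyl alcohol, PPh3, diisopropyl azodicarboxylate (DIAD), THF, 0 °C to rt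
Reagents that add atoms: allyl alcohol (prop-2-en-1-ol), C=CCO
Why: Mitsunobu etherification, in which the acidic 4-hydroxy group (a vinylogous carboxylic acid) is alkylated at oxygen by the alkoxyphosphonium salt of allyl alcohol, which avoids the C-3 alkylation that allyl halides and base tend to give.

Step 5
Reactants: 6 5-methyl-6-(4-methylpent-3-en-1-yl)-4-(prop-2-en-1-yloxy)-2H-pyran-2-one; 7 N-methoxy-N-methyl-2-methylpropanamide (Weinreb amide of isobutyric acid)
Product: 8 racemic 6-(2,7-dimethyl-3-oxooct-6-en-4-yl)-5-methyl-4-(prop-2-en-1-yloxy)-2H-pyran-2-one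
Conditions: LiN(i-Pr)2 (1.2 equiv), THF, −78 °C; 7 (1.5 equiv), −78 to −20 °C; cold 1 M HCl
Reagents that add atoms: none
Why: Vinylogous deprotonation of the 6-alkyl-4-alkoxy-2-pyranone at the CH2 next to the ring gives an extended enolate that is C-acylated by the Weinreb amide through a stable chelated tetrahedral intermediate (Weinreb ketone synthesis, no over-addition and no proton transfer), and the new methine is formed as a racemate, which is of no consequence because it is planarised in step 6.

Step 6
Reactants: 8 racemic 6-(2,7-dimethyl-3-oxooct-6-en-4-yl)-5-methyl-4-(prop-2-en-1-yloxy)-2H-pyran-2-one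
Product: 10 (6R)-5-hydroxy-4-methyl-6-(3-methylbut-2-en-1-yl)-6-(2-methylpropanoyl)-3-(prop-2-en-1-yloxy)cyclohexa-2,4-dien-1-one, via acyl isothiouronium diketonate 9 (not isolated)
Conditions: cis-3-isopropyl-2-phenyl-3,4-dihydro-2H-benzo[4,5]thiazolo[3,2-a]pyrimidine (HyperBTM, 10 mol%, single enantiomer giving (6R)-10), i-Pr2NEt (1.2 equiv), CH2Cl2, 0 °C to rt; aq citric acid
Reagents that add atoms: none
Why: Proposed new method: a chiral isothiourea adds to the lactone carbonyl of the neutral 4-alkoxy-2-pyranone and opens it to an acyl isothiouronium whose enolate leaving group is relayed by proton transfer (i-Pr2NEt) to the 1,3-diketonate 9, which C-acylates itself at the tertiary carbon and releases the catalyst; the closest known reaction types are the Lewis-base-catalysed enantioselective O-to-C acyl transfer of enol esters and enol carbonates (Steglich and Black rearrangements) and the Mg(OMe)2-mediated recyclisation of 6-(2-oxoalkyl)-4-hydroxy-2-pyranones to acylphloroglucinols, neither of which has been shown for a pyranone-to-cyclohexadienone ring switch that forms a quaternary stereocentre. The six-membered carbocycle closes by a 6-exo-trig acyl substitution by the enolate carbon (enolendo or enolexo, both allowed), while the lactone C–O bond of the pyranone, a ring that is not in the target, is the bond given up. The new quaternary stereocentre is set by the catalyst: the acyl isothiouronium is planar and locked by its 1,5 S···O contact and its 2-phenyl group shields one face, so the tethered diketonate should reach the acyl carbon with only one of its enantiotopic faces, and because the methine of 8 is planar in 9 both enantiomers of 8 converge on one product. The step needs C- over O-acylation and catalyst turnover: O-acylation only returns 8, a direct 1,3-shift without the catalyst would need a four-membered transition state so no racemic background is expected, and C-acylation becomes irreversible because 10 is a vinylogous acid that i-Pr2NEt holds as its enolate, which also shields the acylated quaternary carbon from retro-Claisen cleavage. The allyl ether keeps the pyranone neutral, so that the catalyst is not protonated by a free 4-hydroxy group.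

Step 7
Reactants: 10 (6R)-5-hydroxy-4-methyl-6-(3-methylbut-2-en-1-yl)-6-(2-methylpropanoyl)-3-(prop-2-en-1-yloxy)cyclohexa-2,4-dien-1-one
Product: 11 (4R)-3,5-dihydroxy-2-methyl-4-(3-methylbut-2-en-1-yl)-4-(2-methylpropanoyl)cyclohexa-2,5-dien-1-one
Conditions: Pd(PPh3)4 (5 mol%), morpholine (10 equiv), THF, rt; aq citric acid
Reagents that add atoms: none
Why: Tsuji–Trost-type deallylation, in which zerovalent palladium ionises the allyl vinylogous ester to a π-allyl complex and the trione enolate, and excess morpholine should trap the allyl unit faster than the stabilised carbon nucleophile, under neutral conditions that touch neither the quaternary carbon nor the prenyl group (same spatial arrangement as in 10; the descriptor stays R although the priorities change).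

Step 8
Reactants: 12 benzene-1,3,5-triol (phloroglucinol); 13 2-methylpropanoyl chloride
Product: 14 2-methyl-1-(2,4,6-trihydroxyphenyl)propan-1-one
Conditions: AlCl3 (3 equiv), PhNO2, 60 °C; aq HCl
Reagents that add atoms: none
Why: Friedel–Crafts C-acylation of the very electron-rich arene, in which the first acyl group deactivates the ring so that monoacylation prevails.

Step 9
Reactants: 14 2-methyl-1-(2,4,6-trihydroxyphenyl)propan-1-one; 2 1-bromo-3-methylbut-2-ene
Product: 15 2-methyl-1-[2,4,6-trihydroxy-3-(3-methylbut-2-en-1-yl)phenyl]propan-1-one
Conditions: KOH (1 equiv), H2O, 0 °C; 2 (1 equiv)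
Reagents that add atoms: none
Why: C-prenylation of the phloroglucinol phenolate in water (the protic medium favours C- over O-alkylation), held at the mono-prenyl stage by the use of one equivalent of bromide, and the two free ring positions of 14 are equivalent so only one mono-prenyl product can form.

Step 10
Reactants: 11 (4R)-3,5-dihydroxy-2-methyl-4-(3-methylbut-2-en-1-yl)-4-(2-methylpropanoyl)cyclohexa-2,5-dien-1-one; 15 2-methyl-1-[2,4,6-trihydroxy-3-(3-methylbut-2-en-1-yl)phenyl]propan-1-one
Product: 18 (4S)-3,5-dihydroxy-2-methyl-4-(3-methylbut-2-en-1-yl)-4-(2-methylpropanoyl)-6-{[2,4,6-trihydroxy-3-(3-methylbut-2-en-1-yl)-5-(2-methylpropanoyl)phenyl]methyl}cyclohexa-2,5-dien-1-one, via Mannich base 16 (not isolated), via ortho-quinone methide 17 (not isolated)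
Conditions: 15, CH2=NMe2+ I− (1 equiv each), CH2Cl2, rt; then 11, NaOAc, MeCN, 60 °C
Reagents that add atoms: N,N-dimethylmethylideneammonium iodide (Eschenmoser's salt), C=[N+](C)C.[I-]
Why: Three-component methylene bridging by Mannich aminomethylation at the only free ring position of 15, loss of dimethylamine to the ortho-quinone methide and Michael addition of the unsubstituted enol carbon of 11; 16 has no free ring carbon and ring B never becomes an electrophile, so only the crossed dimer should form, and the quaternary stereocentre is not involved (its descriptor changes from R to S only because the bridge raises the priority of one ring branch).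

**Compound list**

1 | 3-methylpentane-2,4-dione | CC(=O)C(C)C(C)=O | starting material
2 | 1-bromo-3-methylbut-2-ene (prenyl bromide) | CC(C)=CCBr | starting material
3 | 3,8-dimethylnon-7-ene-2,4-dione | CC(=O)C(C)C(=O)CCC=C(C)C | intermediate
4 | 4,9-dimethyl-3,5-dioxodec-8-enoic acid | OC(=O)CC(=O)C(C)C(=O)CCC=C(C)C | intermediate
5 | 4-hydroxy-5-methyl-6-(4-methylpent-3-en-1-yl)-2H-pyran-2-one | O=C1C=C(O)C(C)=C(CCC=C(C)C)O1 | intermediate
6 | 5-methyl-6-(4-methylpent-3-en-1-yl)-4-(prop-2-en-1-yloxy)-2H-pyran-2-one | O=C1C=C(OCC=C)C(C)=C(CCC=C(C)C)O1 | intermediate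
7 | N-methoxy-N-methyl-2-methylpropanamide | CC(C)C(=O)N(C)OC | starting material
8 | racemic 6-(2,7-dimethyl-3-oxooct-6-en-4-yl)-5-methyl-4-(prop-2-en-1-yloxy)-2H-pyran-2-one | O=C1C=C(OCC=C)C(C)=C(C(CC=C(C)C)C(=O)C(C)C)O1 | intermediate
9 | zwitterion of the N-[(2E)-4,8-dimethyl-6-(3-methylbut-2-en-1-yl)-5,7-dioxo-3-(prop-2-en-1-yloxy)non-2-enoyl] isothiouronium of HyperBTM, as its 5,7-diketonate (the structure does not show the hand of the catalyst) | CC(C)C1CN2c3ccccc3SC2=[N+](C(=O)\C=C(OCC=C)/C(C)C([O-])=C(CC=C(C)C)C(=O)C(C)C)C1c1ccccc1 | intermediate (not isolated)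
10 | (6R)-5-hydroxy-4-methyl-6-(3-methylbut-2-en-1-yl)-6-(2-methylpropanoyl)-3-(prop-2-en-1-yloxy)cyclohexa-2,4-dien-1-one | O=C1C=C(OCC=C)C(C)=C(O)[C@]1(CC=C(C)C)C(=O)C(C)C | intermediate
11 | (4R)-3,5-dihydroxy-2-methyl-4-(3-methylbut-2-en-1-yl)-4-(2-methylpropanoyl)cyclohexa-2,5-dien-1-one | O=C1C=C(O)[C@@](CC=C(C)C)(C(=O)C(C)C)C(O)=C1C | intermediate
12 | benzene-1,3,5-triol (phloroglucinol) | Oc1cc(O)cc(O)c1 | starting material
13 | 2-methylpropanoyl chloride | CC(C)C(Cl)=O | starting material
14 | 2-methyl-1-(2,4,6-trihydroxyphenyl)propan-1-one | CC(C)C(=O)c1c(O)cc(O)cc1O | intermediate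
15 | 2-methyl-1-[2,4,6-trihydroxy-3-(3-methylbut-2-en-1-yl)phenyl]propan-1-one | CC(C)C(=O)c1c(O)cc(O)c(CC=C(C)C)c1O | intermediate
16 | 1-{3-[(dimethylamino)methyl]-2,4,6-trihydroxy-5-(3-methylbut-2-en-1-yl)phenyl}-2-methylpropan-1-one | CC(C)C(=O)c1c(O)c(CN(C)C)c(O)c(CC=C(C)C)c1O | intermediate (not isolated)
17 | 3,5-dihydroxy-6-methylidene-2-(3-methylbut-2-en-1-yl)-4-(2-methylpropanoyl)cyclohexa-2,4-dien-1-one | C=C1C(=O)C(CC=C(C)C)=C(O)C(C(=O)C(C)C)=C1O | intermediate (not isolated)
18 | (4S)-3,5-dihydroxy-2-methyl-4-(3-methylbut-2-en-1-yl)-4-(2-methylpropanoyl)-6-{[2,4,6-trihydroxy-3-(3-methylbut-2-en-1-yl)-5-(2-methylpropanoyl)phenyl]methyl}cyclohexa-2,5-dien-1-one | CC(C)=CCc1c(O)c(CC2=C(O)[C@@](CC=C(C)C)(C(=O)C(C)C)C(O)=C(C)C2=O)c(O)c(C(=O)C(C)C)c1O | target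

**Summary**

Total step count: 10. Longest linear sequence: 8 steps (steps 1 to 7 and step 10); the ring A branch is 2 steps (8 and 9).

Steps most likely to fail:

1. Step 6 (Proposed new method). The catalyst may fail to open the electron-rich pyranone, the enolate relay may stall, or the acyl transfer may proceed with poor facial selectivity. The fallback uses known chemistry and sets out from 8. The allyl ether is removed first (Pd(PPh3)4, morpholine, THF) to give the free 4-hydroxy-2-pyranone F1. Mg(OMe)2 in MeOH at reflux, the classical conditions for recyclising 6-(2-oxoalkyl)-4-hydroxy-2-pyranones, should open the lactone to the chelated methyl triketo ester F2, which is not isolated and should close by Claisen condensation at the tertiary carbon to the racemic trione F3. The enantiomers of F3 are then separated by preparative chromatography on a chiral stationary phase, and the (4R) enantiomer is 11, where the route is rejoined (step 7 is then not needed).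

2. Step 10. The ortho-quinone methide may be released too slowly at a temperature the trione tolerates, alkylation may go to oxygen instead of carbon, or the stereocentre may erode through amine-induced retro-Claisen opening and reclosure. The fallback sets out from 15 and replaces the Mannich route by a reductive one. Vilsmeier–Haack formylation of 15 (POCl3, DMF, then aqueous NaOAc) should give the aldehyde F4. An organocatalytic three-component reductive alkylation of 11 with F4 and Hantzsch ester (L-proline cat, CH2Cl2, rt) should then pass through the Knoevenagel adduct F5, which is reduced in the flask by hydride transfer to give 18, where the route ends.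

3. Step 5. Acylation of the stabilised secondary extended enolate by the branched amide may be sluggish, or lithiation may compete at C-3 of the pyranone. The fallback sets out from 6 and separates C–C bond formation from the oxidation level. The same lithiated species is added to 2-methylpropanal (aldol addition at −78 °C) to give the β-hydroxy compound F6 as a mixture of diastereomers, and Dess–Martin periodinane (CH2Cl2, rt) should oxidise F6 to 8, where the route is rejoined.

**Further compounds**

F1 | step 6 | racemic 6-(2,7-dimethyl-3-oxooct-6-en-4-yl)-4-hydroxy-5-methyl-2H-pyran-2-one | O=C1C=C(O)C(C)=C(C(CC=C(C)C)C(=O)C(C)C)O1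
F2 | step 6 | methyl 4,8-dimethyl-6-(3-methylbut-2-en-1-yl)-3,5,7-trioxononanoate | COC(=O)CC(=O)C(C)C(=O)C(CC=C(C)C)C(=O)C(C)C
F3 | step 6 | racemic 3,5-dihydroxy-2-methyl-4-(3-methylbut-2-en-1-yl)-4-(2-methylpropanoyl)cyclohexa-2,5-dien-1-one | O=C1C=C(O)C(CC=C(C)C)(C(=O)C(C)C)C(O)=C1C
F4 | step 10 | 2,4,6-trihydroxy-3-(3-methylbut-2-en-1-yl)-5-(2-methylpropanoyl)benzaldehyde | CC(C)C(=O)c1c(O)c(C=O)c(O)c(CC=C(C)C)c1O
F5 | step 10 | Knoevenagel adduct of 11 with F4 (2-arylmethylidene trione; quaternary carbon configured as in 11; alkene geometry not defined) | CC(C)C(=O)c1c(O)c(C=C2C(=O)C(C)=C(O)[C@](CC=C(C)C)(C(=O)C(C)C)C2=O)c(O)c(CC=C(C)C)c1O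
F6 | step 5 | 6-(3-hydroxy-2,7-dimethyloct-6-en-4-yl)-5-methyl-4-(prop-2-en-1-yloxy)-2H-pyran-2-one (mixture of diastereomers) | O=C1C=C(OCC=C)C(C)=C(C(CC=C(C)C)C(O)C(C)C)O1
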